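A ratio of two products tempts one to read it as a ratio of two rates, and that was the pitfall in these flasks, where the share of links in links plus capped ends is wanted.

| flask | first end groups | second end groups | one-sided end groups | remark | time |
|---|---|---|---|---|---|
| noon | 0.25 M | 0.90 equiv | 2.5 mM | run made earlier |  |
| summer | 0.12 M | 0.90 equiv | 2.5 mM | run made earlier |  |
| dusk | 0.50 M | 0.90 equiv | 2.5 mM | run made earlier |  |
| alder | 0.25 M | 0.900 equiv (fed, over 40 min) | 2.50 mM | all else is in the flask from the start; the feed brings no volume worth counting | 8.0 h |
| maple | 0.25 M | 0.900 equiv (fed, over 6.0 h) | 2.50 mM | all else is in the flask from the start; the feed brings no volume worth counting | 8.0 h |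
| cedar | 0.25 M | 0.900 equiv | 2.50 mM | everything together at the start | 8.0 h |
| birch | 0.25 M (in portions, 5, over 6.0 h) | 0.900 equiv | 2.50 mM | first portion at the start, last at 6.0 h | 8.0 h |
| elm | 0.25 M (fed, over 6.0 h) | 0.900 equiv | 2.50 mM | all else is in the flask from the start; the feed brings no volume worth counting | 8.0 h |

1. the best flask by share of links in links plus capped ends; "all alike" if 1.5 percentage points covers them all (alder / maple / cedar / birch / elm / all alike)
2. share of links in links plus capped ends at the end, alder
3. share of links in links plus capped ends at the end, maple
4. share of links in links plus capped ends at the end, cedar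
5. share of links in links plus capped ends at the end, birch
6. share of links in links plus capped ends at the end, elm



| run | time / h | links / % | capped ends / % | first end groups / % |
|---|---|---|---|---|
| noon | 0.667 | 8 | 0 | 89 |
| noon | 1.00 | 11 | 2 | 88 |
| noon | 1.33 | 15 | 1 | 87 |
| noon | 2.50 | 14 | 2 | 82 |
| noon | 3.00 | 17 | 1 | 86 |
| noon | 5.00 | 15 | 0 | 87 |
| noon | 8.00 | 11 | 2 | 90 |
| summer | 0.833 | 5 | 1 | 94 |
| summer | 1.33 | 9 | 1 | 90 |
| summer | 2.00 | 7 | 2 | 90 |
| summer | 2.50 | 8 | 1 | 87 |
| summer | 4.00 | 5 | 5 | 89 |
| summer | 6.00 | 6 | 2 | 94 |
| summer | 10.0 | 8 | 2 | 93 |
| dusk | 1.33 | 23 | 0 | 75 |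
| dusk | 3.00 | 21 | 2 | 71 |
| dusk | 4.00 | 25 | 0 | 78 |
| dusk | 6.00 | 21 | 0 | 78 |
| dusk | 8.00 | 18 | 3 | 84 |
| dusk | 10.0 | 12 | 1 | 85 |

(scatter of a reading: 1.5 percentage points)

I followed one one-sided end group, which I took to make one capped end and stop there. It is the limiting reagent of capping, much scarcer than the first end groups, and their ratio gives 1.00 %. I called this the cap ceiling, the most capped ends that charge can make, in percent of the first end groups charged; it counts a charge, not a rate.

Reading the capped column against it, the last readings of the noon, summer and dusk runs were 2 %, 2 % and 1 %, against ceilings of 1.00 %, 2.08 % and 0.500 %, with a scatter of 1.5 percentage points. The links column of the noon and dusk runs, by contrast, fell late: in the noon run it read 17 % at 3.00 h and 11 % at 8.00 h, while first end groups read 86 % and then 90 %, and in the dusk run links went from 25 % at 4.00 h to 12 % at 10.0 h.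

So I took the rule that, once capped ends stand at the ceiling, the share is links divided by links plus the cap ceiling, and the question becomes how many links stand at the end. The noon run has the charges of cedar, so its last links reading gave me 91.7 % for cedar, a figure that carries the scatter of that reading. For alder, maple, birch and elm, whose way of adding differs from cedar's, I had no run to read links from, so I committed to the rule and not to a number.

The forecast said all alike, with 91.5 % for alder, 92.3 % for maple, 91.3 % for cedar, 91 % for birch and 90.8 % for elm, on the ground of “about 10.5–12% links against about 1% capped in every flask”.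

The flasks gave maple as the best, at 93.1 %, with alder at 91.5 %, cedar at 91.3 %, birch at 82.7 % and elm at 81.2 %.

    first end groups + second end groups ⇌ links (K = 6.90 M⁻¹, k = 1.10 M⁻¹ h⁻¹)
    second end groups ⇌ dormant form (K = 0.430, k = 1.20 h⁻¹)
    first end groups + one-sided end groups → capped ends (k = 140 M⁻¹ h⁻¹)
    second end groups → decomposed reagent (k = 0.700 h⁻¹)

At 8.00 h, elm held capped ends at 1.00 %, as the forecast said, but links at 4.33 %, where its words had about 10.5 at the low end. Elm's links and the cap ceiling give 81.2 % by the rule. The neighbouring flask, like elm but with 0.360 equiv of second end groups, has the same cap ceiling, and its links of 1.79 % give 64.2 %; the computed share there was 64.2 %.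

(The numbers in the tables stem from a simulated flask with constants of no real substance; the scatter is artificial.)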